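Start with the easy step. L and E join one to one to give G under the catalyst Q, so E is the limiting reagent of the gamma run, and G there cannot pass 1.00 M, which is 50.0% of the L charged.

| setting | eta | theta | zeta | alpha | gamma |
|---|---|---|---|---|---|
| L | 1.00 M | 1.50 M | 1.00 M | 1.00 M | 2.00 M |
| E | 1.00 M | 1.00 M | 1.50 M | 1.00 M | 1.00 M |
| Q | 0.00500 M | 0.00500 M | 0.00500 M | 0.00750 M | 0.00250 M |
| time |  |  |  |  | 100 min |

| run | time / min | [G] / M |
|---|---|---|
| eta run | 14 | 0.340 |
| eta run | 29 | 0.535 |
| eta run | 43 | 0.649 |
| eta run | 57 | 0.703 |
| eta run | 71 | 0.743 |
| eta run | 86 | 0.768 |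
| eta run | 100 | 0.775 |
| theta run | 14 | 0.407 |
| theta run | 29 | 0.640 |
| theta run | 43 | 0.763 |
| theta run | 57 | 0.836 |
| theta run | 71 | 0.881 |
| theta run | 86 | 0.901 |
| theta run | 100 | 0.924 |
| zeta run | 14 | 0.404 |
| zeta run | 29 | 0.617 |
| zeta run | 43 | 0.706 |
| zeta run | 57 | 0.758 |
| zeta run | 71 | 0.779 |
| zeta run | 86 | 0.795 |
| zeta run | 100 | 0.796 |
| alpha run | 14 | 0.459 |
| alpha run | 29 | 0.671 |
| alpha run | 43 | 0.765 |
| alpha run | 57 | 0.821 |
| alpha run | 71 | 0.840 |
| alpha run | 86 | 0.846 |
| alpha run | 100 | 0.866 |

(each reading ± 0.005 M)

- Overall: L + E -> G, with Q as catalyst.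
- Constant volume, constant temperature.
- Bound and free are read together.
- An order is taken over about fifteen percent of the charge, up and down.

- the exponent of [L] in the starting rate at the charge of the eta run (at the point where two percent of the L have become G) (one fixed amount of G, the same in the runs compared)
- the exponent of [Q] in the starting rate at the charge of the eta run (at the point where two percent of the L have become G)
- G in the gamma run at 100 min, as a share of the L charged

That ceiling is one extreme version of the flask, a Q that works until E is gone. The other extreme is a fixed ration, where each Q makes a set number of G and stops. The last eta reading gives 155 G per Q, which in the gamma run means 0.388 M, or 19.4% of the L.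

Test the ration on the alpha run. It promises 1.16 M there, more than the 0.866 M read at 100 min. The curves flatten, then, but the height at 100 min grows more slowly than [Q], so I take the ration as a floor and expect the gamma run between the two extremes.

Where it lies depends on how fast a flask walks along a known curve. My own reckoning uses a clock factor, the speed of a flask along the eta curve. The first readings of the theta and eta runs give an order in [L] of 0.444, which I take as about 0.5. I take the order in [Q] as 1, since each Q runs its own cycle. For the gamma run:

clock factor = ([Q] ratio to eta) × ([L] ratio to eta)^0.5 = 0.707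

clock time = 100 min × clock factor = 70.7 min

The eta run reads 0.743 M at 71 min, so I expect 37.1% of the L, less than the ceiling.

The forecast gives 0.55 (0.35 to 0.75) for the order in [L], 1.2 (1 to 1.45) for the order in [Q], and 33% (26% to 39%) for the gamma run, on the ground that “The catalyst is dying.” Its order in [Q] and its yield both differ from mine.

The simulation gives 0.50, 1.0 and 38.6%.

    Q + L → QL (12.72 M⁻¹ min⁻¹)
    QL + E → G + Q (12.18 M⁻¹ min⁻¹)
    2 L → Ky (0.003798 M⁻¹ min⁻¹)
    Q + G → Vy + G (0.05334 M⁻¹ min⁻¹)

For the alpha run the clock factor is 1.50. With the eta run as the yardstick for rates at equal G, the rate ratio stood at 1.5 for the alpha run. On the gamma run the factor gave 37.1%, which is 1.5 percentage points below the value found. Two steps acting together lower G in the gamma run at 100 min, the turning of Q + G into Vy + G and of two L into Ky: without the first it gives 44.0%, and without the second 42.3%.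

The data come from a simulation with made-up constants, and the scatter is random.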